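**Strategy.** Ring B is disconnected across C7–C8 and C9–C10. The C8(C17)–C9(C11) unit of the target is a but-2-yne oxidised at both ends, and C10 with its methyl, C5 and C6–C7 form a 2-methyl-1-vinylcyclohexene that already contains ring A and the C4 quaternary centre. A Lewis-acid-promoted Diels–Alder reaction of this diene ester with 4-silyloxybut-2-ynal therefore closes ring B in one operation, creates quaternary C10 and leaves C8=C9 tetrasubstituted with an aldehyde at C11 and an allylic oxygen at C17. The aldehyde later receives C12–C16 by a Wittig reaction; the C17 oxygen is spent in a palladium/formate reductive transposition that installs the 8(17)-methylene and 9α-H.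

Key step: step 6

Remark: labdane numbering is used for all bicyclic compounds (α = face opposite the C10 methyl, C20); in step 1 the antipode of the phase-transfer catalyst is taken to be the one that delivers the (R)-keto ester.

**Step 1**
Reactants: 1 methyl 2-oxocyclohexane-1-carboxylate
Product: 2 methyl (R)-1-methyl-2-oxocyclohexane-1-carboxylate
Conditions: MeI, C2-symmetric N-spiro binaphthyl quaternary ammonium bromide (2 mol%), K2CO3 (solid), toluene, 0 °C
Reagents that add atoms: iodomethane, CI
Why: Asymmetric phase-transfer C-alkylation of a cyclic β-keto ester, in which the enolate is methylated as a tight ion pair with the chiral ammonium cation that shields one enolate face and so sets the quaternary centre (future C4, R).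

**Step 2**
Reactants: 2 methyl (R)-1-methyl-2-oxocyclohexane-1-carboxylate
Product: 4 methyl (1R,3RS)-1,3-dimethyl-2-oxocyclohexane-1-carboxylate, via lithium enolate 3 (not isolated)
Conditions: LDA, THF, −78 °C; MeI, −78 → 0 °C
Reagents that add atoms: iodomethane, CI
Why: Kinetic enolate alkylation: C1 is quaternary, so only the α'-CH2 can be deprotonated, and SN2 methylation brings in the future C20; the new C3 centre forms as an epimer mixture that is erased in step 3.

**Step 3**
Reactants: 4 methyl (1R,3RS)-1,3-dimethyl-2-oxocyclohexane-1-carboxylate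
Product: 6 methyl (R)-1,3-dimethyl-2-{[(trifluoromethyl)sulfonyl]oxy}cyclohex-2-ene-1-carboxylate, via potassium enolate 5 (not isolated)
Conditions: KHMDS, THF, −78 → 0 °C; PhNTf2, −78 °C → rt
Reagents that add atoms: N-phenylbis(trifluoromethanesulfonimide), O=S(=O)(N(c1ccccc1)S(=O)(=O)C(F)(F)F)C(F)(F)F
Why: Enolate O-sulfonylation (enol triflate formation); the ketone can enolise only towards the methyl-bearing carbon, so a single tetrasubstituted enol triflate should result and the quaternary stereocentre is untouched.

**Step 4**
Reactants: 6 methyl (R)-1,3-dimethyl-2-{[(trifluoromethyl)sulfonyl]oxy}cyclohex-2-ene-1-carboxylate; 7 tributyl(vinyl)stannane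
Product: 8 methyl (R)-1,3-dimethyl-2-vinylcyclohex-2-ene-1-carboxylate
Conditions: Pd(PPh3)4 (5 mol%), LiCl, THF, reflux
Reagents that add atoms: none
Why: Stille cross-coupling of a vinyl triflate with a vinylstannane, a reaction established for 2,6,6-trisubstituted cyclohexenyl triflates, brings in C6–C7 and avoids a carbonyl addition/dehydration sequence that a β-keto ester tolerates poorly.

**Step 5**
Reactants: 9 tert-butyldimethyl(prop-2-yn-1-yloxy)silane
Product: 12 4-(tert-butyldimethylsilyloxy)but-2-ynal, via lithium acetylide 10 (not isolated), via lithium hemiaminal alkoxide 11 (not isolated)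
Conditions: n-BuLi, THF, −78 °C; DMF, −78 → 0 °C; inverse quench into aq. KH2PO4/MTBE, 0 °C
Reagents that add atoms: N,N-dimethylformamide, CN(C)C=O
Why: Formylation of a lithium acetylide with DMF; the tetrahedral adduct persists until the buffered inverse quench, which releases the ynal without conjugate addition of dimethylamine.

**Step 6**
Reactants: 8 methyl (R)-1,3-dimethyl-2-vinylcyclohex-2-ene-1-carboxylate; 12 4-(tert-butyldimethylsilyloxy)but-2-ynal
Product: 13 methyl 17-(tert-butyldimethylsilyloxy)-11-oxo-12,13,14,15,16-pentanorlabda-5,8-dien-18-oate (4α-CO2Me, 4β-Me, 10β-Me)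
Conditions: Me2AlCl (1.2 equiv, precomplexed with 12), CH2Cl2, −78 → −30 °C
Reagents that add atoms: none
Why: Me2AlCl binds the aldehyde and lowers the LUMO of the ynal, so a normal-electron-demand but asynchronous [4+2] cycloaddition should take place in which the unsubstituted, most nucleophilic diene terminus C7 bonds first to the β-carbon C8 while positive character builds up at the tertiary allylic carbon C10, which then bonds to the α-carbon C9. The closest known reaction type is the Diels–Alder reaction of 2-methyl-1-vinylcyclohexenes with acetylenic carbonyl dienophiles, here in its Lewis-acid-promoted ynal form. Ring B is closed by intermolecular [4+2] cycloaddition (suprafacial on both partners) as a six-membered 1,4-cyclohexadiene that cannot aromatise because C10 is quaternary. C10 is the only new stereocentre and is controlled by the C4 quaternary centre: the dienophile must add to the α-face, the face of the C18 ester, so that C20 ends up β and cis to C19. In the planar s-cis diene C6–H lies in the plane beside the pseudoequatorial C4 substituent, which should favour the flat ester there and turn the C19 methyl pseudoaxial, where it blocks the β-face 1,3 to the forming C9–C10 bond. Regioselectivity is secured by the polarisation named above and the low temperature, whereas the facial preference rests on a small methyl-versus-ester difference, so both C10 epimers may form and would be separated by chromatography here.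

**Step 7**
Reactants: 13 methyl 17-(tert-butyldimethylsilyloxy)-11-oxo-12,13,14,15,16-pentanorlabda-5,8-dien-18-oate
Product: 14 methyl 17-(tert-butyldimethylsilyloxy)-11-oxo-12,13,14,15,16-pentanorlabd-8-en-18-oate (5α-H, trans-decalin)
Conditions: H2 (1–3 atm), 10% Pd/C, EtOAc, rt
Reagents that add atoms: none
Why: Heterogeneous hydrogenation selects the trisubstituted C5=C6 over the tetrasubstituted, conjugated C8=C9 (as in the reduction of drima-5,8-diene diesters), and hydrogen is delivered to the α-face because the 1,3-diaxial C19 and C20 methyls cover the β-face, which sets C5 (5α-H).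

**Step 8**
Reactants: 15 (R)-4-methyldihydrofuran-2(3H)-one
Product: 16 methyl (R)-4-bromo-3-methylbutanoate
Conditions: HBr (g), MeOH, 0 °C → rt
Reagents that add atoms: hydrogen bromide, Br; methanol, CO
Why: Acid-mediated lactone opening (SN2 attack of bromide at the O–CH2 carbon) combined with Fischer esterification; the future C13 stereocentre is not a reacting centre and is carried through unchanged.

**Step 9**
Reactants: 16 methyl (R)-4-bromo-3-methylbutanoate
Product: 17 [(2R)-4-methoxy-2-methyl-4-oxobutyl]triphenylphosphonium bromide
Conditions: PPh3, MeCN, reflux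
Reagents that add atoms: triphenylphosphine, c1ccc(cc1)P(c1ccccc1)c1ccccc1
Why: SN2 quaternisation of triphenylphosphine by the primary bromide gives the Wittig salt without touching the stereocentre.

**Step 10**
Reactants: 14 methyl 17-(tert-butyldimethylsilyloxy)-11-oxo-12,13,14,15,16-pentanorlabd-8-en-18-oate; 17 [(2R)-4-methoxy-2-methyl-4-oxobutyl]triphenylphosphonium bromide
Product: 19 dimethyl (11Z,13R)-17-(tert-butyldimethylsilyloxy)labda-8,11-diene-15,18-dioate, via phosphorus ylide 18 (not isolated)
Conditions: 17, NaHMDS (1.0 equiv), THF, −78 → 0 °C; then 14, −78 °C → rt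
Reagents that add atoms: none
Why: Wittig olefination with a non-stabilised ylide, made with one equivalent of base so that the ester is not enolised, should convert the hindered enal (comparable to β-cyclocitral) into the (Z)-alkene, whose geometry is irrelevant because it is reduced in step 11.

**Step 11**
Reactants: 19 dimethyl (11Z,13R)-17-(tert-butyldimethylsilyloxy)labda-8,11-diene-15,18-dioate
Product: 20 dimethyl (13S)-17-(tert-butyldimethylsilyloxy)labd-8-ene-15,18-dioate
Conditions: 2-nitrobenzenesulfonylhydrazide (excess), Et3N, CH2Cl2, rt
Reagents that add atoms: none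
Why: Diimide reduction transfers H2 in a concerted syn fashion to the disubstituted C11=C12 only, since tetrasubstituted C8=C9 is inert to diimide, and it causes neither double-bond migration nor allylic C–O hydrogenolysis.

**Step 12**
Reactants: 20 dimethyl (13S)-17-(tert-butyldimethylsilyloxy)labd-8-ene-15,18-dioate
Product: 21 dimethyl (13S)-17-hydroxylabd-8-ene-15,18-dioate
Conditions: TBAF, THF, 0 °C → rt
Reagents that add atoms: none
Why: Fluoride-mediated cleavage of the silyl ether (strong Si–F bond) frees the C17 allylic alcohol and leaves both esters intact.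

**Step 13**
Reactants: 21 dimethyl (13S)-17-hydroxylabd-8-ene-15,18-dioate
Product: 22 dimethyl (13S)-17-(formyloxy)labd-8-ene-15,18-dioate
Conditions: AcOCHO, pyridine, CH2Cl2, 0 °C
Reagents that add atoms: acetic formic anhydride, CC(=O)OC=O
Why: O-Formylation of the primary allylic alcohol with the mixed anhydride, which reacts at its formyl carbon, gives the substrate for the palladium step.

**Step 14**
Reactants: 22 dimethyl (13S)-17-(formyloxy)labd-8-ene-15,18-dioate
Product: 23 dimethyl (13S)-labd-8(17)-ene-15,18-dioate (9α-H)
Conditions: Pd2(dba)3·CHCl3 (2.5 mol%), n-Bu3P (5 mol%), THF, rt → 40 °C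
Reagents that add atoms: none
Why: Palladium-catalysed hydrogenolysis of an allylic formate with allylic transposition: Pd(0) ionises the C17–O bond from the less hindered α-face, the π-allylpalladium formate loses CO2, and the resulting hydride is delivered from palladium to the more substituted terminus C9 on that same face, which should give the 8(17)-methylene and set C9 (9α-H, side chain equatorial).

**Step 15**
Reactants: 23 dimethyl (13S)-labd-8(17)-ene-15,18-dioate
Product: 24 (13S)-18-methoxy-18-oxolabd-8(17)-en-15-oic acid, i.e. (3S)-5-[(1S,4aR,5R,8aR)-5-(methoxycarbonyl)-5,8a-dimethyl-2-methylidenedecahydronaphthalen-1-yl]-3-methylpentanoic acid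
Conditions: LiOH·H2O, THF/MeOH/H2O, 0 °C → rt; then dilute HCl to pH 3
Reagents that add atoms: lithium hydroxide, [Li+].[OH-]
Why: Saponification distinguishes the two methyl esters by steric access: the C15 ester on a CH2 group is hydrolysed at room temperature, whereas the tertiary, neopentyl-type C18 ester at C4 resists hydroxide under these conditions.

**Compound list**

1 | methyl 2-oxocyclohexane-1-carboxylate | COC(=O)C1CCCCC1=O | starting material
2 | methyl (R)-1-methyl-2-oxocyclohexane-1-carboxylate | O=C1CCCC[C@@]1(C)C(=O)OC | intermediate
3 | lithium enolate of 2 (not isolated) | [Li+].[O-]C1=CCCC[C@@]1(C)C(=O)OC | intermediate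
4 | methyl (1R,3RS)-1,3-dimethyl-2-oxocyclohexane-1-carboxylate (C3 epimer mixture) | CC1CCC[C@@](C)(C(=O)OC)C1=O | intermediate
5 | potassium enolate of 4 (not isolated) | [K+].[O-]C1=C(C)CCC[C@@]1(C)C(=O)OC | intermediate
6 | methyl (R)-1,3-dimethyl-2-{[(trifluoromethyl)sulfonyl]oxy}cyclohex-2-ene-1-carboxylate | O=S(=O)(OC1=C(C)CCC[C@@]1(C)C(=O)OC)C(F)(F)F | intermediate
7 | tributyl(vinyl)stannane | C=C[Sn](CCCC)(CCCC)CCCC | starting material
8 | methyl (R)-1,3-dimethyl-2-vinylcyclohex-2-ene-1-carboxylate | C=CC1=C(C)CCC[C@@]1(C)C(=O)OC | intermediate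
9 | tert-butyldimethyl(prop-2-yn-1-yloxy)silane | C#CCO[Si](C)(C)C(C)(C)C | starting material
10 | lithium acetylide of 9 (not isolated) | [Li+].[C-]#CCO[Si](C)(C)C(C)(C)C | intermediate
11 | lithium 4-(tert-butyldimethylsilyloxy)-1-(dimethylamino)but-2-yn-1-olate (not isolated) | [Li+].[O-]C(N(C)C)C#CCO[Si](C)(C)C(C)(C)C | intermediate
12 | 4-(tert-butyldimethylsilyloxy)but-2-ynal | O=CC#CCO[Si](C)(C)C(C)(C)C | intermediate
13 | methyl 17-(tert-butyldimethylsilyloxy)-11-oxo-12,13,14,15,16-pentanorlabda-5,8-dien-18-oate (4α-CO2Me, 4β-Me, 10β-Me) | O=CC1=C(CO[Si](C)(C)C(C)(C)C)CC=C2[C@]1(C)CCC[C@@]2(C)C(=O)OC | intermediate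
14 | methyl 17-(tert-butyldimethylsilyloxy)-11-oxo-12,13,14,15,16-pentanorlabd-8-en-18-oate (5α-H) | O=CC1=C(CO[Si](C)(C)C(C)(C)C)CC[C@@H]2[C@]1(C)CCC[C@@]2(C)C(=O)OC | intermediate
15 | (R)-4-methyldihydrofuran-2(3H)-one | O=C1C[C@@H](C)CO1 | starting material
16 | methyl (R)-4-bromo-3-methylbutanoate | COC(=O)C[C@@H](C)CBr | intermediate
17 | [(2R)-4-methoxy-2-methyl-4-oxobutyl]triphenylphosphonium bromide | COC(=O)C[C@@H](C)C[P+](c1ccccc1)(c1ccccc1)c1ccccc1.[Br-] | intermediate
18 | methyl (3R)-3-methyl-4-(triphenyl-λ5-phosphanylidene)butanoate (ylide, not isolated) | COC(=O)C[C@@H](C)C=P(c1ccccc1)(c1ccccc1)c1ccccc1 | intermediate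
19 | dimethyl (11Z,13R)-17-(tert-butyldimethylsilyloxy)labda-8,11-diene-15,18-dioate | COC(=O)C[C@@H](C)/C=C\C1=C(CO[Si](C)(C)C(C)(C)C)CC[C@@H]2[C@]1(C)CCC[C@@]2(C)C(=O)OC | intermediate
20 | dimethyl (13S)-17-(tert-butyldimethylsilyloxy)labd-8-ene-15,18-dioate | COC(=O)C[C@@H](C)CCC1=C(CO[Si](C)(C)C(C)(C)C)CC[C@@H]2[C@]1(C)CCC[C@@]2(C)C(=O)OC | intermediate
21 | dimethyl (13S)-17-hydroxylabd-8-ene-15,18-dioate | COC(=O)C[C@@H](C)CCC1=C(CO)CC[C@@H]2[C@]1(C)CCC[C@@]2(C)C(=O)OC | intermediate
22 | dimethyl (13S)-17-(formyloxy)labd-8-ene-15,18-dioate | COC(=O)C[C@@H](C)CCC1=C(COC=O)CC[C@@H]2[C@]1(C)CCC[C@@]2(C)C(=O)OC | intermediate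
23 | dimethyl (13S)-labd-8(17)-ene-15,18-dioate (5α-H, 9α-H, 10β-Me) | C=C1CC[C@@H]2[C@](C)(CCC[C@@]2(C)C(=O)OC)[C@H]1CC[C@H](C)CC(=O)OC | intermediate
24 | (13S)-18-methoxy-18-oxolabd-8(17)-en-15-oic acid (CNP0135192.1) | C=C1CC[C@@H]2[C@](C)(CCC[C@@]2(C)C(=O)OC)[C@H]1CC[C@H](C)CC(=O)O | target

**Totals.** 15 steps in all; longest linear sequence 12 steps (steps 1–4, 6, 7, 10–15).

**Steps most likely to fail**

Step 6. The dienophile may add to both faces of the diene with little preference, because attack syn to the C19 methyl competes with the wanted attack on the ester face; Lewis-acid-induced ene-type or oligomerisation pathways may also lower the yield. The fallback moves the stereocontrol from the substrate to the reagent. Setting out again from 8 and 12, the cycloaddition would be run as a catalyst-controlled asymmetric Diels–Alder reaction of the acetylenic aldehyde with a chiral boron Lewis acid (a Brønsted-acid-assisted binaphthol boronate or a triflimide-activated proline-derived oxazaborolidinium ion), a known reaction class for ynals. Because the intrinsic bias of the enantiopure diene is weak, the catalyst antipode matched to α-face attack would dominate the facial choice. The route is rejoined at 13 and no new compound arises.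

Step 14. Hydride may be delivered to C17 instead of C9, which would give the tetrasubstituted 8-ene with a C17 methyl, or ionisation of the hindered allylic formate may be so slow that loss of the formyl group takes over. The fallback is a metal-free, sigmatropic reductive transposition. Setting out from allylic alcohol 21, a Mitsunobu reaction with 2-nitrobenzenesulfonylhydrazide (PPh3, DEAD, THF, −30 °C) would give dimethyl (13S)-17-[1-(2-nitrobenzenesulfonyl)hydrazin-1-yl]labd-8-ene-15,18-dioate F1. On warming to room temperature F1 loses the sulfinic acid to give the allylic diazene dimethyl (13S)-17-diazenyllabd-8-ene-15,18-dioate F2. F2 expels N2 in a retro-ene reaction that moves the alkene to C8=C17 and places hydrogen on C9 from the less hindered α-face. This rejoins the route at 23 and bypasses step 13.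

Step 1. Ion pairing with the small electrophile MeI and the small methyl ester may give insufficient enantiofacial discrimination, with some O-methylation as a side reaction. The fallback uses auxiliary control through a chiral enamine. Setting out from 1, condensation with L-valine tert-butyl ester (cat. BF3·OEt2, benzene, reflux, removal of water) would give the enamino ester methyl 2-{[(2S)-1-tert-butoxy-3-methyl-1-oxobutan-2-yl]amino}cyclohex-1-ene-1-carboxylate F3. Lithiation (LDA, toluene, −78 °C) and methylation with MeI follow, in the presence of the coordinating additive (HMPA or THF/1,3-dioxolane) that steers alkylation to the required face; the sense of induction of such lithiated enamines is known to depend on the ligand. This would give the imine methyl (1R)-2-{[(2S)-1-tert-butoxy-3-methyl-1-oxobutan-2-yl]imino}-1-methylcyclohexane-1-carboxylate F4, which dilute aqueous acid hydrolyses to 2 with return of the amino ester.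

**Further compounds**

F0 | step 6 | none | none
F1 | step 14 | dimethyl (13S)-17-[1-(2-nitrobenzenesulfonyl)hydrazin-1-yl]labd-8-ene-15,18-dioate | COC(=O)C[C@@H](C)CCC1=C(CN(N)S(=O)(=O)c3ccccc3[N+](=O)[O-])CC[C@@H]2[C@]1(C)CCC[C@@]2(C)C(=O)OC
F2 | step 14 | dimethyl (13S)-17-diazenyllabd-8-ene-15,18-dioate | COC(=O)C[C@@H](C)CCC1=C(CN=N)CC[C@@H]2[C@]1(C)CCC[C@@]2(C)C(=O)OC
F3 | step 1 | methyl 2-{[(2S)-1-tert-butoxy-3-methyl-1-oxobutan-2-yl]amino}cyclohex-1-ene-1-carboxylate | COC(=O)C1=C(N[C@@H](C(C)C)C(=O)OC(C)(C)C)CCCC1
F4 | step 1 | methyl (1R)-2-{[(2S)-1-tert-butoxy-3-methyl-1-oxobutan-2-yl]imino}-1-methylcyclohexane-1-carboxylate | CC(C)[C@H](N=C1CCCC[C@@]1(C)C(=O)OC)C(=O)OC(C)(C)C
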